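The dihydropyran ring of the cyclopenta[c]pyran core is divided into two three-atom units: C1–O–C3, an aryl oxocarbenium ion whose oxygen carries the α-CH2 of the isovaleryl ketone, and C7a–C4a–C4, a cyclopentenyl carbinol silyl ether used as a homoenolate equivalent. One Lewis-acid operation unites them: Prins addition forms C1–C7a, a 1,2-hydride shift turns the carbinol into the C4 methyl ketone and sets C4a–H, and aldol condensation of C3 onto C4 creates the ring C3=C4 bond. The precursors are an acyclic bis(2-oxoalkyl) acetal of the chromone aldehyde and an enantioenriched 3-methylcyclopentenyl silyl ether; the C7 methyl controls C7a, C4a and C1.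

Key step: step 9

Remark: C1, C3, C4, C4a, C5, C6, C7 and C7a are the locants of the hexahydrocyclopenta[c]pyran core of the target and primed locants belong to the chromone; paraformaldehyde is counted as formaldehyde 13.

Step 1
Reactants: 1 cyclopent-2-en-1-one
Product: 3 (3S)-3-methylcyclopent-1-en-1-yl trifluoromethanesulfonate, via methylzinc enolate 2 (not isolated)
Conditions: Me2Zn (1.5 equiv), Cu(OTf)2 (2 mol%), BINOL-derived phosphoramidite ligand (4 mol%), toluene, −30 °C; then Tf2O (1.6 equiv), −30 → 0 °C
Reagents that add atoms: dimethylzinc C[Zn]C; trifluoromethanesulfonic anhydride O=S(=O)(OS(=O)(=O)C(F)(F)F)C(F)(F)F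
Why: Copper-catalysed asymmetric conjugate addition followed by O-triflation of the regiodefined zinc enolate; the ligand enantiomer is chosen so that methyl adds to the enone face that gives the (S) centre (C7), and the enolate fixes the double bond between C4a and C7a.

Step 2
Reactants: 3 (3S)-3-methylcyclopent-1-en-1-yl trifluoromethanesulfonate; 4 acetaldehyde
Product: 5 1-[(3S)-3-methylcyclopent-1-en-1-yl]ethan-1-ol (both carbinol epimers)
Conditions: CrCl2 (4 equiv), NiCl2 (1 mol%), DMF, 23 °C
Reagents that add atoms: none
Why: Nozaki–Hiyama–Kishi coupling, in which nickel activates the alkenyl triflate and the alkenylchromium reagent adds chemoselectively to the aldehyde; C7 is untouched and the new carbinol centre, formed as a mixture, is erased in step 9.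

Step 3
Reactants: 5 1-[(3S)-3-methylcyclopent-1-en-1-yl]ethan-1-ol
Product: 6 triethyl{1-[(3S)-3-methylcyclopent-1-en-1-yl]ethoxy}silane
Conditions: TESCl, imidazole, CH2Cl2, 0 → 23 °C
Reagents that add atoms: chlorotriethylsilane CC[Si](Cl)(CC)CC
Why: Standard silyl ether formation; the triethylsilyl group blocks O-attack on the oxocarbenium ion of step 9 and later leaves from the C4 oxygen.

Step 4
Reactants: 7 1-(2-hydroxy-6-methylphenyl)ethan-1-one
Product: 9 5-methyl-2-(methylsulfanyl)-4H-chromen-4-one, via potassium chromene-2-thiolate 8 (not isolated)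
Conditions: KOtBu (3.1 equiv), CS2, THF, 0 → 23 °C; then MeI (3.1 equiv), 0 → 23 °C
Reagents that add atoms: carbon disulfide S=C=S; iodomethane CI
Why: Claisen-type C-dithiocarboxylation of the methyl ketone, cyclisation of the phenoxide with loss of hydrosulfide and S-methylation of the soft thiolate should give the 2-(methylsulfanyl)chromone; no stereocentre is formed.

Step 5
Reactants: 9 5-methyl-2-(methylsulfanyl)-4H-chromen-4-one
Product: 10 5-methyl-2-(methylsulfanyl)-4-oxo-4H-chromene-3-carbaldehyde
Conditions: POCl3, DMF, 0 → 60 °C; aq. NaOAc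
Reagents that add atoms: N,N-dimethylformamide CN(C)C=O; water O
Why: Vilsmeier–Haack formylation at C3', the nucleophilic β-carbon of the cyclic α-oxo ketene O,S-acetal; no stereocentre is formed.

Step 6
Reactants: 10 5-methyl-2-(methylsulfanyl)-4-oxo-4H-chromene-3-carbaldehyde
Product: 11 2-methoxy-5-methyl-4-oxo-4H-chromene-3-carbaldehyde
Conditions: NaOMe (1.05 equiv), MeOH–THF, 0 °C
Reagents that add atoms: sodium methoxide C[O-].[Na+]
Why: Addition–elimination (nucleophilic vinylic substitution) at C2', which is doubly activated by the 4-oxo and 3-formyl groups, with methanethiolate as the leaving group; no stereocentre is formed.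

Step 7
Reactants: 12 3-methylbutanal; 13 formaldehyde (as paraformaldehyde)
Product: 15 4-methyl-1-[(trimethylsilyl)oxy]pentan-2-one, via hydroxy ketone 14 (not isolated)
Conditions: thiazolium salt precatalyst (5 mol%), iPr2NEt (10 mol%), THF, 60 °C; then TMSCl, Et3N, 0 °C
Reagents that add atoms: chlorotrimethylsilane C[Si](C)(C)Cl
Why: Carbene-catalysed cross-acyloin reaction (hydroxymethylation), in which the Breslow intermediate of 12 adds to formaldehyde, followed by silylation in the same flask; no stereocentre is formed.

Step 8
Reactants: 11 2-methoxy-5-methyl-4-oxo-4H-chromene-3-carbaldehyde; 15 4-methyl-1-[(trimethylsilyl)oxy]pentan-2-one (2.2 equiv)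
Product: 16 1,1'-{[(2-methoxy-5-methyl-4-oxo-4H-chromen-3-yl)methylene]bis(oxy)}bis(4-methylpentan-2-one)
Conditions: TMSOTf (5 mol%), CH2Cl2, −78 → −40 °C; pyridine quench
Reagents that add atoms: none
Why: TMSOTf-catalysed acetalisation of the aldehyde with two equivalents of the silyl ether, driven by formation of hexamethyldisiloxane; the acetal carbon is not stereogenic.

Step 9
Reactants: 16 1,1'-{[(2-methoxy-5-methyl-4-oxo-4H-chromen-3-yl)methylene]bis(oxy)}bis(4-methylpentan-2-one); 6 triethyl{1-[(3S)-3-methylcyclopent-1-en-1-yl]ethoxy}silane (1.5 equiv)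
Product: 19 3-[(1R,4aS,7S,7aR)-4,7-dimethyl-3-(3-methylbutanoyl)-1,4a,5,6,7,7a-hexahydrocyclopenta[c]pyran-1-yl]-2-methoxy-5-methyl-4H-chromen-4-one, via oxocarbenium triflate 17 (not isolated), via keto ether 18 (not isolated)
Conditions: TMSOTf (1.2 equiv), 2,6-di-tert-butyl-4-methylpyridine (0.2 equiv), CH2Cl2, −78 → −30 °C; then 0 °C; aq. NaHCO3
Reagents that add atoms: none
Why: Proposed new method: TMSOTf ionises acetal 16 to the chromonyl-stabilised oxocarbenium ion 17, which adds in Prins fashion to the ring CH of the trisubstituted alkene of 6 (C1–C7a), the tertiary C4a cation being quenched by a 1,2-hydride shift from the silyloxy carbon to give the C4 methyl ketone of 18 and Et3SiOTf (the allylic silyl ether acts as a homoenolate equivalent), and the silyl triflate then drives aldol condensation of the O–CH2 carbon C3 onto C4 to form C3=C4. The closest known reaction types are Prins–pinacol (semipinacol-terminated Prins) additions of acetals to allylic silyl ethers and the intramolecular aldol cyclodehydration of α-alkoxy ketones onto ketones, as in the Rap–Stoermer benzofuran synthesis. The pyran ring closes by a 6-(enolexo)-exo-trig aldol addition followed by dehydration into conjugation with the ketone and the ring oxygen. C7a should be set by attack of 17 anti to the C7 methyl; C4a by hydride delivery anti to the new C1–C7a bond (net trans addition across the alkene), which puts the acetyl and C1 arms cis, the only arrangement that closes the ring readily; C1 is expected to equilibrate by reversible C1–O ionisation to the epimer with the aryl group pseudo-equatorial and trans to C7. The step needs Markovnikov attack at C7a, secured by the tertiary cation at C4a, and aldolisation through C3 and not through C4a, secured because only the C3 adduct can dehydrate to the push–pull enone.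

Compound list
1 | cyclopent-2-en-1-one | O=C1C=CCC1 | starting material
2 | methylzinc (3S)-3-methylcyclopent-1-en-1-olate | C[Zn]OC1=C[C@@H](C)CC1 | intermediate
3 | (3S)-3-methylcyclopent-1-en-1-yl trifluoromethanesulfonate | O=S(=O)(OC1=C[C@@H](C)CC1)C(F)(F)F | intermediate
4 | acetaldehyde | CC=O | starting material
5 | 1-[(3S)-3-methylcyclopent-1-en-1-yl]ethan-1-ol (both carbinol epimers) | CC(O)C1=C[C@@H](C)CC1 | intermediate
6 | triethyl{1-[(3S)-3-methylcyclopent-1-en-1-yl]ethoxy}silane | CC(O[Si](CC)(CC)CC)C1=C[C@@H](C)CC1 | intermediate
7 | 1-(2-hydroxy-6-methylphenyl)ethan-1-one | CC(=O)c1c(C)cccc1O | starting material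
8 | potassium 5-methyl-4-oxo-4H-chromene-2-thiolate | Cc1cccc2oc([S-])cc(=O)c12.[K+] | intermediate
9 | 5-methyl-2-(methylsulfanyl)-4H-chromen-4-one | CSc1cc(=O)c2c(C)cccc2o1 | intermediate
10 | 5-methyl-2-(methylsulfanyl)-4-oxo-4H-chromene-3-carbaldehyde | CSc1oc2cccc(C)c2c(=O)c1C=O | intermediate
11 | 2-methoxy-5-methyl-4-oxo-4H-chromene-3-carbaldehyde | COc1oc2cccc(C)c2c(=O)c1C=O | intermediate
12 | 3-methylbutanal | CC(C)CC=O | starting material
13 | formaldehyde (as paraformaldehyde) | C=O | starting material
14 | 1-hydroxy-4-methylpentan-2-one | CC(C)CC(=O)CO | intermediate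
15 | 4-methyl-1-[(trimethylsilyl)oxy]pentan-2-one | CC(C)CC(=O)CO[Si](C)(C)C | intermediate
16 | 1,1'-{[(2-methoxy-5-methyl-4-oxo-4H-chromen-3-yl)methylene]bis(oxy)}bis(4-methylpentan-2-one) | COc1oc2cccc(C)c2c(=O)c1C(OCC(=O)CC(C)C)OCC(=O)CC(C)C | intermediate
17 | [(2-methoxy-5-methyl-4-oxo-4H-chromen-3-yl)methylidene](4-methyl-2-oxopentyl)oxonium trifluoromethanesulfonate | COc1oc2cccc(C)c2c(=O)c1C=[O+]CC(=O)CC(C)C.[O-]S(=O)(=O)C(F)(F)F | intermediate
18 | 1-{[(1R,2S,5S)-2-acetyl-5-methylcyclopentyl](2-methoxy-5-methyl-4-oxo-4H-chromen-3-yl)methoxy}-4-methylpentan-2-one (C1 epimers) | COc1oc2cccc(C)c2c(=O)c1C(OCC(=O)CC(C)C)[C@@H]1[C@@H](C)CC[C@@H]1C(C)=O | intermediate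
19 | 3-[(1R,4aS,7S,7aR)-4,7-dimethyl-3-(3-methylbutanoyl)-1,4a,5,6,7,7a-hexahydrocyclopenta[c]pyran-1-yl]-2-methoxy-5-methyl-4H-chromen-4-one | COc1oc2cccc(C)c2c(=O)c1[C@@H]1OC(C(=O)CC(C)C)=C(C)[C@H]2CC[C@H](C)[C@H]21 | target

Total step count: 9 steps.
Longest linear sequence: 5 steps (steps 4, 5, 6, 8 and 9, from 7 to 19).

Steps most likely to fail

Step 9 (Proposed new method). The stabilised ion 17 may add too slowly, so that ionisation of the allylic silyl ether to an allyl cation competes. The C4a cation may lose a proton instead of accepting hydride, and unselective reprotonation would then erode the cis ring fusion. Ion 17 may also oligomerise through its enolisable ketone arm.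

Step 8. Acetal formation may stall because the aldehyde is a deactivated vinylogous ester, or the 2'-methoxy group may be lost by addition–elimination at C2'. The fallback sets out from 11 and 15 and comes back at 17. No acetal is isolated: 11, 15 (1.1 equiv) and 6 are combined and TMSOTf (1.1 equiv) is added at −78 °C, so that the aldehyde and the silyl ether give 17 directly in the flask (in situ oxocarbenium generation from an aldehyde and a silyl ether, as in silyl-modified Sakurai reactions), which goes on to 19 as in step 9. This fallback makes no new compound (entry F0).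

Step 5. Formylation may fail through low nucleophilicity of C3' or through chlorination of the chromone by the Vilsmeier reagent. The fallback sets out from 9 and comes back at 11, so it also bypasses step 6. Oxidation with mCPBA (2.2 equiv) should give 5-methyl-2-(methylsulfonyl)-4H-chromen-4-one F1; NaOMe in MeOH should displace the sulfinate to give 2-methoxy-5-methyl-4H-chromen-4-one F2; NIS in MeCN should iodinate C3' to give 3-iodo-2-methoxy-5-methyl-4H-chromen-4-one F3; iodine–magnesium exchange with iPrMgCl·LiCl (THF, −40 °C) and a DMF quench should give 11.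

Further compounds
F0 | step 8 | none | none
F1 | step 5 | 5-methyl-2-(methylsulfonyl)-4H-chromen-4-one | CS(=O)(=O)c1cc(=O)c2c(C)cccc2o1
F2 | step 5 | 2-methoxy-5-methyl-4H-chromen-4-one | COc1cc(=O)c2c(C)cccc2o1
F3 | step 5 | 3-iodo-2-methoxy-5-methyl-4H-chromen-4-one | COc1oc2cccc(C)c2c(=O)c1I
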